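**Retrosynthetic overview**

1. Sigmoidin D (24) ⇐ hydrogenolysis of four benzyl ethers ⇐ (2S)-flavanone 23 ⇐ copper hydride asymmetric 1,4-reduction of flavone 22. The C2=C3 double bond is a temporary higher oxidation level that this reduction removes.
2. Flavone 22 ⇐ one-operation annulation of aryne 20 (from silyl triflate 8) with arylpropiolic acid 19. The acid oxygen becomes O1 (bound to C8a), the acyl carbon C4 moves onto C4a, and O1 then closes onto C2.
3. Enabling feature: in ring A the ether oxygen O1 (on C8a) and the ketone carbon C4 (on C4a) sit on neighbouring ring carbons, with the C5 oxygen directly beside C4a. A 3-alkoxyaryne therefore takes oxygen at C8a and acyl at C4a, and because O1 and C4 are 1,3-related through C2–C3 in ring C, one carboxylic acid supplies O1, C4, C3 and C2.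
4. Acid 19 ⇐ Sonogashira coupling of iodide 17 ⇐ (3S)-chromanol 16 ⇐ Jacobsen epoxidation and hydride opening of chromene 14 ⇐ propargyl ether Claisen from 10. Aryne precursor 8 ⇐ carbamate-directed ortho-silylation of 1.
5. Ring order: the dihydropyran ring fused to ring B first (step 6), ring C (the pyranone) last (step 11); rings A and B are bought as phenols.

Key step: step 11

Remark: the target is read as the (2S)-flavanone carrying a (3S)-3-hydroxy-2,2-dimethylchroman unit. Compounds 1, 9, 11 and 18 are assumed to be commercial.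

**Route**

Step 1
Reactants: 1 3,5-bis(benzyloxy)phenol
Product: 2 3,5-bis(benzyloxy)phenyl N-(propan-2-yl)carbamate
Conditions: i-PrNCO, Et3N (cat.), CH2Cl2, rt
Reagents that add atoms: isopropyl isocyanate, CC(C)N=C=O
Why: Base-catalysed addition of the phenol to the isocyanate (carbamoylation) installs an N-monoalkyl carbamate that later serves as ortho-directing group and is cleavable under mild base.

Step 2
Reactants: 2 3,5-bis(benzyloxy)phenyl N-(propan-2-yl)carbamate
Product: 6 3,5-bis(benzyloxy)-2-(trimethylsilyl)phenyl N-(propan-2-yl)carbamate, via N-silyl carbamate 3 (not isolated), via aryllithium 4 (not isolated), via N-silyl C-silyl carbamate 5 (not isolated)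
Conditions: TBSOTf, TMEDA, Et2O, 0 °C to rt; then n-BuLi, TMEDA, −78 °C; then Me3SiCl, −78 °C to rt; aq. NaHSO4 work-up
Reagents that add atoms: chlorotrimethylsilane, C[Si](C)(C)Cl; tert-butyldimethylsilyl triflate, CC(C)(C)[Si](C)(C)OS(=O)(=O)C(F)(F)F (its silyl group is carried only by 3, 4 and 5)
Why: Directed ortho-metalation: in-flask N-silylation masks the N–H, the O-carbamate then directs lithiation to the position between itself and a benzyloxy group (the two ortho positions are equivalent), Me3SiCl traps the aryllithium, and aqueous acid removes the N-silyl group.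

Step 3
Reactants: 6 3,5-bis(benzyloxy)-2-(trimethylsilyl)phenyl N-(propan-2-yl)carbamate
Product: 8 3,5-bis(benzyloxy)-2-(trimethylsilyl)phenyl trifluoromethanesulfonate, via silylphenol 7 (not isolated)
Conditions: DBU, Et2NH, MeCN, 40 °C; then PhNTf2, rt
Reagents that add atoms: N-phenylbis(trifluoromethanesulfonimide), O=S(=O)(N(c1ccccc1)S(=O)(=O)C(F)(F)F)C(F)(F)F
Why: E1cB cleavage of the N-monoalkyl carbamate (the isocyanate is trapped by diethylamine) frees the hindered silylphenol, which is triflated in the same flask to give the o-silylaryl triflate aryne precursor.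

Step 4
Reactants: 9 2-(benzyloxy)phenol
Product: 10 2-(benzyloxy)-4-iodophenol
Conditions: NaI, NaOH, MeOH, 0 °C; aq. NaOCl added slowly
Reagents that add atoms: sodium iodide, [Na+].[I-]
Why: Electrophilic aromatic iodination of the phenoxide by hypoiodite formed in the flask should go para to the free hydroxyl, the most activated and least hindered position.

Step 5
Reactants: 10 2-(benzyloxy)-4-iodophenol; 11 3-chloro-3-methylbut-1-yne
Product: 12 2-(benzyloxy)-4-iodo-1-[(2-methylbut-3-yn-2-yl)oxy]benzene
Conditions: K2CO3, KI (cat.), acetone, 60 °C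
Reagents that add atoms: none
Why: Williamson-type O-alkylation of the phenoxide by the tertiary propargylic chloride gives the aryl 1,1-dimethylpropargyl ether needed for chromene formation.

Step 6
Reactants: 12 2-(benzyloxy)-4-iodo-1-[(2-methylbut-3-yn-2-yl)oxy]benzene
Product: 14 8-(benzyloxy)-6-iodo-2,2-dimethyl-2H-chromene, via allenylphenol 13 (not isolated)
Conditions: N,N-diethylaniline, 190 °C
Reagents that add atoms: none
Why: Aryl propargyl ether Claisen rearrangement onto the only free ortho position, followed by 1,5-hydrogen shift and oxa-6π electrocyclisation, is the classical thermal route to 2,2-dimethylchromenes.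

Step 7
Reactants: 14 8-(benzyloxy)-6-iodo-2,2-dimethyl-2H-chromene
Product: 15 (3S,4S)-8-(benzyloxy)-3,4-epoxy-6-iodo-2,2-dimethylchromane
Conditions: (S,S)-Jacobsen catalyst [(S,S)-N,N'-bis(3,5-di-tert-butylsalicylidene)-1,2-cyclohexanediaminomanganese chloride, C36H52ClMnN2O2, trivalent manganese] (5 mol%), 4-phenylpyridine N-oxide, aq. NaOCl (pH 11.3), CH2Cl2, 0 °C; used crude
Reagents that add atoms: sodium hypochlorite, [Na+].[O-]Cl
Why: Jacobsen–Katsuki epoxidation of the cis-disubstituted, aryl-conjugated chromene olefin, for which the (S,S)-salen ligand should select the face giving the (3S,4S)-oxide as is general for 2,2-dimethylchromenes; this sets the chroman C3 centre.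

Step 8
Reactants: 15 (3S,4S)-8-(benzyloxy)-3,4-epoxy-6-iodo-2,2-dimethylchromane
Product: 16 (3S)-8-(benzyloxy)-6-iodo-2,2-dimethylchroman-3-ol
Conditions: LiBHEt3, THF, −78 to 0 °C; then H2O
Reagents that add atoms: none
Why: SN2 hydride opening of the epoxide at the benzylic C4 (activated by the arene and less hindered than C3, which is flanked by the quaternary C2) leaves the C3–O bond untouched, so the (3S) configuration is retained; the basic hydride avoids acid-induced rearrangement of the labile epoxide.

Step 9
Reactants: 16 (3S)-8-(benzyloxy)-6-iodo-2,2-dimethylchroman-3-ol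
Product: 17 (3S)-3,8-bis(benzyloxy)-6-iodo-2,2-dimethylchromane
Conditions: NaH, BnBr, Bu4NI (cat.), DMF, 0 °C to rt
Reagents that add atoms: benzyl bromide, BrCc1ccccc1
Why: Williamson etherification of the secondary alkoxide protects the alcohol against O-arylation by the aryne, with a group that leaves together with the aryl benzyl ethers at the end.

Step 10
Reactants: 17 (3S)-3,8-bis(benzyloxy)-6-iodo-2,2-dimethylchromane; 18 propiolic acid
Product: 19 3-[(3S)-3,8-bis(benzyloxy)-2,2-dimethylchroman-6-yl]prop-2-ynoic acid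
Conditions: Pd(PPh3)4 (5 mol%, zerovalent palladium), DBU, DMSO, 35 °C; then aq. HCl
Reagents that add atoms: none
Why: Copper-free Sonogashira coupling of an aryl iodide with propiolic acid (as its carboxylate) is an established route to arylpropiolic acids, and the low temperature should suppress decarboxylation.

Step 11
Reactants: 8 3,5-bis(benzyloxy)-2-(trimethylsilyl)phenyl trifluoromethanesulfonate (1.5 equiv); 19 3-[(3S)-3,8-bis(benzyloxy)-2,2-dimethylchroman-6-yl]prop-2-ynoic acid
Product: 22 5,7-bis(benzyloxy)-2-[(3S)-3,8-bis(benzyloxy)-2,2-dimethylchroman-6-yl]-4H-chromen-4-one, via aryne 20 (not isolated), via hydroxyaryl ynone 21 (not isolated)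
Conditions: CsF (4 equiv), THF, 125 °C, sealed tube
Reagents that add atoms: none
Why: Fluoride converts 8 into 3,5-bis(benzyloxy)benzyne 20, and the caesium carboxylate of 19 adds through oxygen to the aryne carbon remote from the neighbouring benzyloxy group, because that carbon is the more electrophilic end of the distorted 3-alkoxyaryne and the resulting aryl anion sits beside the inductively stabilising oxygen. The aryl anion then attacks the ester carbonyl (4-exo-trig), and the four-membered alkoxide opens to the 2-acylphenoxide 21, a net insertion of the aryne into the acyl C–O bond that places O1 on C8a and C4 on C4a. The phenoxide adds to the ynone terminus in a 6-endo-dig oxa-Michael closure of ring C, and protonation at C3 by the acid proton gives the flavone. The closest known reaction type is the fluoride-mediated coupling of arynes with carboxylic acids to give o-hydroxyaryl ketones and, from arylpropiolic acids, flavones. No stereocentre is formed, since C2 is sp2 here and is set in step 12, and the (3S) benzyl ether cannot epimerise under these conditions. The step needs three selectivities: the sense of aryne addition (secured by the benzyloxy group beside the triple bond; the opposite sense would give the 6,8-dioxygenated isomer), acyl capture over protonation of the aryl anion (favoured by the high temperature, the aprotic medium and the Z-ester conformation that presents the carbonyl and turns the alkyne away), and 6-endo over 5-exo closure (reversible addition in an aprotic medium favours the chromone).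

Step 12
Reactants: 22 5,7-bis(benzyloxy)-2-[(3S)-3,8-bis(benzyloxy)-2,2-dimethylchroman-6-yl]-4H-chromen-4-one
Product: 23 (2S)-5,7-bis(benzyloxy)-2-[(3S)-3,8-bis(benzyloxy)-2,2-dimethylchroman-6-yl]-2,3-dihydro-4H-chromen-4-one
Conditions: Cu(OAc)2·H2O (5 mol%), (S)-DTBM-SEGPHOS (5.5 mol%), (EtO)2MeSiH, t-BuOH, toluene, 0 °C to rt
Reagents that add atoms: none
Why: Copper hydride-catalysed asymmetric conjugate reduction, a reaction type established for β,β-disubstituted enones and 2-substituted chromones, delivers hydride to one face of C2 under ligand control (the remote C3 centre should have no influence; the (S)-ligand is assigned provisionally for the 2S product and its antipode is used if a model flavone shows the opposite sense), while tert-butanol protonates the copper enolate before retro-oxa-Michael opening can erode C2.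

Step 13
Reactants: 23 (2S)-5,7-bis(benzyloxy)-2-[(3S)-3,8-bis(benzyloxy)-2,2-dimethylchroman-6-yl]-2,3-dihydro-4H-chromen-4-one
Product: 24 sigmoidin D, (2S)-5,7-dihydroxy-2-[(3S)-3,8-dihydroxy-2,2-dimethylchroman-6-yl]-2,3-dihydro-4H-chromen-4-one
Conditions: H2 (1 atm), Pd(OH)2/C, EtOAc–MeOH, rt
Reagents that add atoms: none
Why: Catalytic hydrogenolysis should cleave the three aryl benzyl ethers and the secondary alkyl benzyl ether under neutral conditions that neither open the flavanone ring by retro-oxa-Michael reaction nor epimerise C2 or C3.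

**Compound list**

1 | 3,5-bis(benzyloxy)phenol | Oc1cc(OCc2ccccc2)cc(OCc2ccccc2)c1 | starting material
2 | 3,5-bis(benzyloxy)phenyl N-(propan-2-yl)carbamate | CC(C)NC(=O)Oc1cc(OCc2ccccc2)cc(OCc2ccccc2)c1 | intermediate
3 | 3,5-bis(benzyloxy)phenyl N-(tert-butyldimethylsilyl)-N-(propan-2-yl)carbamate | CC(C)N(C(=O)Oc1cc(OCc2ccccc2)cc(OCc2ccccc2)c1)[Si](C)(C)C(C)(C)C | intermediate
4 | 2-lithio derivative of 3 | CC(C)N(C(=O)Oc1cc(OCc2ccccc2)cc(OCc2ccccc2)c1[Li])[Si](C)(C)C(C)(C)C | intermediate
5 | 3,5-bis(benzyloxy)-2-(trimethylsilyl)phenyl N-(tert-butyldimethylsilyl)-N-(propan-2-yl)carbamate | CC(C)N(C(=O)Oc1cc(OCc2ccccc2)cc(OCc2ccccc2)c1[Si](C)(C)C)[Si](C)(C)C(C)(C)C | intermediate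
6 | 3,5-bis(benzyloxy)-2-(trimethylsilyl)phenyl N-(propan-2-yl)carbamate | CC(C)NC(=O)Oc1cc(OCc2ccccc2)cc(OCc2ccccc2)c1[Si](C)(C)C | intermediate
7 | 3,5-bis(benzyloxy)-2-(trimethylsilyl)phenol | Oc1cc(OCc2ccccc2)cc(OCc2ccccc2)c1[Si](C)(C)C | intermediate
8 | 3,5-bis(benzyloxy)-2-(trimethylsilyl)phenyl trifluoromethanesulfonate | C[Si](C)(C)c1c(OCc2ccccc2)cc(OCc2ccccc2)cc1OS(=O)(=O)C(F)(F)F | intermediate
9 | 2-(benzyloxy)phenol | Oc1ccccc1OCc1ccccc1 | starting material
10 | 2-(benzyloxy)-4-iodophenol | Oc1ccc(I)cc1OCc1ccccc1 | intermediate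
11 | 3-chloro-3-methylbut-1-yne | C#CC(C)(C)Cl | starting material
12 | 2-(benzyloxy)-4-iodo-1-[(2-methylbut-3-yn-2-yl)oxy]benzene | C#CC(C)(C)Oc1ccc(I)cc1OCc1ccccc1 | intermediate
13 | 2-(benzyloxy)-4-iodo-6-(3-methylbuta-1,2-dien-1-yl)phenol | CC(C)=C=Cc1cc(I)cc(OCc2ccccc2)c1O | intermediate
14 | 8-(benzyloxy)-6-iodo-2,2-dimethyl-2H-chromene | CC1(C)Oc2c(OCc3ccccc3)cc(I)cc2C=C1 | intermediate
15 | (3S,4S)-8-(benzyloxy)-3,4-epoxy-6-iodo-2,2-dimethylchromane | CC1(C)Oc2c(OCc3ccccc3)cc(I)cc2[C@@H]3O[C@H]13 | intermediate
16 | (3S)-8-(benzyloxy)-6-iodo-2,2-dimethylchroman-3-ol | CC1(C)Oc2c(OCc3ccccc3)cc(I)cc2C[C@@H]1O | intermediate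
17 | (3S)-3,8-bis(benzyloxy)-6-iodo-2,2-dimethylchromane | CC1(C)Oc2c(OCc3ccccc3)cc(I)cc2C[C@@H]1OCc1ccccc1 | intermediate
18 | propiolic acid (prop-2-ynoic acid) | C#CC(=O)O | starting material
19 | 3-[(3S)-3,8-bis(benzyloxy)-2,2-dimethylchroman-6-yl]prop-2-ynoic acid | CC1(C)Oc2c(OCc3ccccc3)cc(C#CC(=O)O)cc2C[C@@H]1OCc1ccccc1 | intermediate
20 | 3,5-bis(benzyloxy)benzyne (1,2-didehydro-3,5-bis(benzyloxy)benzene) | C1#CC(OCc2ccccc2)=CC(OCc2ccccc2)=C1 | intermediate
21 | 1-[2,4-bis(benzyloxy)-6-hydroxyphenyl]-3-[(3S)-3,8-bis(benzyloxy)-2,2-dimethylchroman-6-yl]prop-2-yn-1-one | CC1(C)Oc2c(OCc3ccccc3)cc(C#CC(=O)c3c(O)cc(OCc4ccccc4)cc3OCc3ccccc3)cc2C[C@@H]1OCc1ccccc1 | intermediate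
22 | 5,7-bis(benzyloxy)-2-[(3S)-3,8-bis(benzyloxy)-2,2-dimethylchroman-6-yl]-4H-chromen-4-one | CC1(C)Oc2c(OCc3ccccc3)cc(-c3cc(=O)c4c(OCc5ccccc5)cc(OCc5ccccc5)cc4o3)cc2C[C@@H]1OCc1ccccc1 | intermediate
23 | (2S)-5,7-bis(benzyloxy)-2-[(3S)-3,8-bis(benzyloxy)-2,2-dimethylchroman-6-yl]-2,3-dihydro-4H-chromen-4-one | CC1(C)Oc2c(OCc3ccccc3)cc([C@@H]3CC(=O)c4c(OCc5ccccc5)cc(OCc5ccccc5)cc4O3)cc2C[C@@H]1OCc1ccccc1 | intermediate
24 | sigmoidin D, (2S)-5,7-dihydroxy-2-[(3S)-3,8-dihydroxy-2,2-dimethylchroman-6-yl]-2,3-dihydro-4H-chromen-4-one | CC1(C)Oc2c(O)cc([C@@H]3CC(=O)c4c(O)cc(O)cc4O3)cc2C[C@@H]1O | target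

**Step count and risks**

Total step count: 13. Steps 1–3 give aryne precursor 8, steps 4–10 give acid 19, and steps 11–13 join the two and finish.
Longest linear sequence: 10 steps (steps 4 to 13).

Steps most likely to fail:

Step 11. The aryl anion may be protonated before it reaches the ester carbonyl, which gives the aryl ester instead of the ketone. The propiolate may also decarboxylate at 125 °C, or the phenoxide may close 5-exo instead of 6-endo. The fallback leaves the aryne chemistry and builds the same flavone by the chalcone route. It sets out from iodide 17: iodine–magnesium exchange (i-PrMgCl·LiCl, THF, 0 °C) and quenching with DMF should give (3S)-3,8-bis(benzyloxy)-2,2-dimethylchromane-6-carbaldehyde F1. Claisen–Schmidt condensation of F1 with purchased 1-[2,4-bis(benzyloxy)-6-hydroxyphenyl]ethan-1-one F2 (KOH, EtOH, rt) should give (2E)-1-[2,4-bis(benzyloxy)-6-hydroxyphenyl]-3-[(3S)-3,8-bis(benzyloxy)-2,2-dimethylchroman-6-yl]prop-2-en-1-one F3. Oxidative cyclisation of F3 (I2 cat., DMSO, 120 °C) comes back to the route at flavone 22.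

Step 12. Hydride delivery to the very electron-rich vinylogous ester may be slow or poorly face-selective, and retro-oxa-Michael opening of the copper enolate may erode the configuration at C2. The fallback sets out from flavone 22 and uses asymmetric hydrogenation instead of hydride conjugate addition. Ru(cod)(2-methylallyl)2 with the chiral N-heterocyclic carbene made from 1,3-bis[(R)-1-(naphthalen-1-yl)ethyl]-4,5-dihydroimidazolium tetrafluoroborate and KOt-Bu (H2 under high pressure, toluene–hexane) is a catalyst type known to hydrogenate flavones enantioselectively. It should reduce both the C2=C3 and C4=O bonds to give (2S)-5,7-bis(benzyloxy)-2-[(3S)-3,8-bis(benzyloxy)-2,2-dimethylchroman-6-yl]chroman-4-ol F4 as a mixture of C4 epimers. Dess–Martin oxidation of F4 (CH2Cl2, rt) comes back to the route at flavanone 23.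

Step 13. Over-reduction may cleave the benzylic C2–O1 bond and open ring C to a dihydrochalcone, or the hindered secondary benzyl ether may cleave incompletely. The fallback sets out from 23 and replaces hydrogenolysis by Lewis-acid dealkylation: BCl3 with pentamethylbenzene as benzyl-cation scavenger (CH2Cl2, −78 °C, then MeOH quench) should remove all four benzyl groups and arrive directly at target 24. It forms no new numbered compound.

Further compounds
F1 | step 11 | (3S)-3,8-bis(benzyloxy)-2,2-dimethylchromane-6-carbaldehyde | CC1(C)Oc2c(OCc3ccccc3)cc(C=O)cc2C[C@@H]1OCc1ccccc1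
F2 | step 11 | 1-[2,4-bis(benzyloxy)-6-hydroxyphenyl]ethan-1-one (purchased building block of the fallback) | CC(=O)c1c(O)cc(OCc2ccccc2)cc1OCc1ccccc1
F3 | step 11 | (2E)-1-[2,4-bis(benzyloxy)-6-hydroxyphenyl]-3-[(3S)-3,8-bis(benzyloxy)-2,2-dimethylchroman-6-yl]prop-2-en-1-one | CC1(C)Oc2c(OCc3ccccc3)cc(/C=C/C(=O)c3c(O)cc(OCc4ccccc4)cc3OCc3ccccc3)cc2C[C@@H]1OCc1ccccc1
F4 | step 12 | (2S)-5,7-bis(benzyloxy)-2-[(3S)-3,8-bis(benzyloxy)-2,2-dimethylchroman-6-yl]chroman-4-ol (C4 epimers) | CC1(C)Oc2c(OCc3ccccc3)cc([C@@H]3CC(O)c4c(OCc5ccccc5)cc(OCc5ccccc5)cc4O3)cc2C[C@@H]1OCc1ccccc1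
F0 | step 13 | none | none
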